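A direct plan would start from ring A: double C-prenylation of 2,4-dihydroxyacetophenone A1 to the 3,5-diprenyl ketone A2 and silylation of the 4-hydroxyl to the aryl silyl ether A3.
It would then O-allylate the remaining phenol with tert-butyl 4-methoxycinnamyl carbonate A4, using [Ir(cod)Cl]2 and a chiral phosphoramidite, to the branched (S)-allyl aryl ether A5.
It would end with enol silylation of the acetyl group to the silyl enol ether A6, ring-closing metathesis to the 4,7-bis(silyloxy)-2H-chromene A7 and desilylation.
Weak point (a) would be the double prenylation of the resorcinol ketone: nothing controls C- against O-alkylation or the degree of alkylation, so most of the material would be lost in the first operation.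
Weak point (b) would be the allylic etherification: the only stereocentre would depend on a di-ortho-substituted, hydrogen-bonded 2-acylphenoxide attacking the hindered end of an electron-rich cinnamyl system that ionises reversibly.
Weak point (c) would be the late metathesis that closes ring C on a 1,1-disubstituted silyl enol ether beside two prenyl alkenes, after an enolisation next to a doubly activated ether C–H; this is the step least welcome on advanced material.
Four of its operations (phenol silylation, carbonate formation, enol silylation, desilylation) would add no skeletal bond.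

**Plan of the new route**
The retrosynthesis cuts ring A at C8–C8a and C4a–C5 (Diels–Alder retron) and ring C at O1–C8a and C2–C3 (aldol retron); no bond to an existing arene is made.
Ring B comes from 4-methoxybenzaldehyde; ring C is made first, as a 6-sulfonyl-2,3-dihydro-4H-pyran-4-one with C2 set by a catalytic asymmetric aldol addition; ring A is made last, in the final step, on the C4a=C8a bond of ring C.
The feature that allows this is the pattern of ring A, a 4-acylresorcinol: C7–OH is para to the acyl-bearing C4a, O1 sits on C8a, C5 is unsubstituted, and C6–C7–C8 with its two prenyl groups is symmetrical about C7.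
C5–C8 therefore map onto a 1-amino-3-siloxydiene made from a symmetrical ketone, and C4a=C8a onto a β-sulfonyl enone (an ynone equivalent).
No phenol is prenylated (both prenyl groups arrive inside the ketone), no hindered phenoxide is allylated (O1–C2 is the former aldehyde C–O bond), no metathesis is needed and no protecting group is carried.

Key step: step 7

Assumption: (S)-BINOL is written in step 2 on the expectation that its titanium complex directs the nucleophile to the Si face of an aryl aldehyde; should the aldol prove to be R, (R)-BINOL is used and nothing else changes.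

Step 1
Reactants: 1 4,4-bis(methylsulfanyl)but-3-en-2-one
Product: 3 1,1-bis(methylsulfanyl)-3-(trimethylsilyloxy)buta-1,3-diene, via lithium enolate 2 (not isolated)
Conditions: LiN(iPr)2 (1.05 equiv), THF, −78 °C; Me3SiCl (1.2 equiv), −78 → 0 °C; pentane, filtration, used crude
Reagents that add atoms: chlorotrimethylsilane, C[Si](C)(C)Cl
Why: Kinetic deprotonation of the methyl group (the only enolisable position) and O-silylation (silyl enol ether formation) should give a 2-siloxydiene whose terminal CH2 is activated directly by the siloxy group and vinylogously by the two thioether donors.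

Step 2
Reactants: 3 1,1-bis(methylsulfanyl)-3-(trimethylsilyloxy)buta-1,3-diene; 4 4-methoxybenzaldehyde
Product: 6 (2S)-2-(4-methoxyphenyl)-6-(methylsulfanyl)-2,3-dihydro-4H-pyran-4-one, via aldol 5 (not isolated)
Conditions: Ti(OiPr)4 (10 mol%), (S)-BINOL (20 mol%), 4 Å MS, Et2O, −20 °C; then CF3CO2H (0.3 equiv), wet CH2Cl2, 0 °C; NaHCO3
Reagents that add atoms: none
Why: Catalytic asymmetric Mukaiyama aldol addition of the siloxydiene terminus to the titanium-bound aldehyde (the first stage of the formal hetero-Diels–Alder reactions of 1-heteroatom-3-siloxydienes), in which the BINOL–titanium complex shields one face so that C–C bond formation on the Si face sets C2 as S; acid then frees the hydroxyl from its silyl ether and adds it 6-endo to the ketene dithioacetal carbon with loss of one methanethiol, which closes ring C without touching the C–O bond of the stereocentre.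

Step 3
Reactants: 6 (2S)-2-(4-methoxyphenyl)-6-(methylsulfanyl)-2,3-dihydro-4H-pyran-4-one
Product: 7 (2S)-6-(methanesulfonyl)-2-(4-methoxyphenyl)-2,3-dihydro-4H-pyran-4-one
Conditions: mCPBA (2.2 equiv), NaHCO3, CH2Cl2, 0 °C → rt; Na2S2O3/NaHCO3 wash; dried and used without chromatography
Reagents that add atoms: 3-chloroperoxybenzoic acid, OOC(=O)c1cccc(Cl)c1
Why: Oxidation of the vinylogous thioester sulfur to the sulfone, the acceptor-substituted alkene and the anisyl ring being inert to the peracid at this temperature; the sulfone turns C6 into an ynone-level carbon and supplies the leaving group for the later aromatisation.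

Step 4
Reactants: 8 6-methylhept-5-en-2-one; 9 1-bromo-3-methylbut-2-ene
Product: 11 2,10-dimethylundeca-2,9-dien-6-one, via lithium enolate 10 (not isolated)
Conditions: LiN(iPr)2 (1.05 equiv), THF, −78 °C (ketone added to the base); 9 (1.1 equiv), DMPU, −78 → −20 °C; distillation
Reagents that add atoms: none
Why: Kinetic deprotonation of the methyl ketone at the methyl group and SN2 alkylation of the lithium enolate by the allylic bromide (regioselective ketone alkylation) should turn the methyl group into a second 4-methylpent-3-enyl arm, which gives a ketone that is symmetrical about its carbonyl.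

Step 5
Reactants: 11 2,10-dimethylundeca-2,9-dien-6-one
Product: 12 (1E)-1-(dimethylamino)-7-methyl-2-(3-methylbut-2-en-1-yl)octa-1,6-dien-3-one
Conditions: tBuOCH(NMe2)2 (1.2 equiv), PhMe, 90 °C; volatiles removed in vacuo
Reagents that add atoms: tert-butoxybis(dimethylamino)methane, CC(C)(C)OC(N(C)C)N(C)C
Why: Aminomethylenation of an α-methylene ketone (enaminone formation); the two α-positions of the symmetrical ketone are equivalent, so one regioisomer should form, and the vinylogous amide is deactivated towards a second condensation.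

Step 6
Reactants: 12 (1E)-1-(dimethylamino)-7-methyl-2-(3-methylbut-2-en-1-yl)octa-1,6-dien-3-one
Product: 14 (1E,3Z)-3-{[tert-butyl(dimethyl)silyl]oxy}-N,N,7-trimethyl-2-(3-methylbut-2-en-1-yl)octa-1,3,6-trien-1-amine, via potassium dienolate 13 (not isolated)
Conditions: KN(SiMe3)2 (1.05 equiv), THF, −78 °C; tBuMe2SiCl (1.1 equiv), −78 °C → rt; pentane, filtration under Ar, used crude
Reagents that add atoms: tert-butyl(chloro)dimethylsilane, CC(C)(C)[Si](C)(C)Cl
Why: α'-Deprotonation of the vinylogous amide and O-silylation of the cross-conjugated enolate is the standard preparation of 1-amino-3-siloxy-1,3-dienes; the enolate geometry should place the C4 substituent outside the s-cis diene, and the amino group already lies trans to the acyl carbon.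

Step 7
Reactants: 7 (2S)-6-(methanesulfonyl)-2-(4-methoxyphenyl)-2,3-dihydro-4H-pyran-4-one; 14 (1E,3Z)-3-{[tert-butyl(dimethyl)silyl]oxy}-N,N,7-trimethyl-2-(3-methylbut-2-en-1-yl)octa-1,3,6-trien-1-amine
Product: 17 (2S)-7-hydroxy-2-(4-methoxyphenyl)-6,8-bis(3-methylbut-2-en-1-yl)-2,3-dihydro-4H-chromen-4-one (lespeflorin A1), via cycloadduct 15 (not isolated), via aryl silyl ether 16 (not isolated)
Conditions: 14 (1.4 equiv), PhMe, 4 Å MS, 0 °C → rt (→ 45 °C if needed); then Bu4NF (1.5 equiv), AcOH (2 equiv), THF, 0 °C; pH 7 phosphate buffer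
Reagents that add atoms: none
Why: Proposed new method: the nucleophilic terminus C4 of diene 14 should bond to C6 of 7 (the carbon that carries O1 and the sulfonyl group, later C8a) and C1 of 14 to C5 of 7 (later C4a), in a Diels–Alder reaction or its stepwise Michael–Mannich equivalent, to give 15; 15 should then lose methanesulfinate from C8a by E1cB through the C4 enolate and dimethylamine from C5 together with the C8 proton, the acid and the amine neutralising each other, which leaves the aromatic silyl ether 16, and buffered fluoride frees the phenol. The closest known reaction type is the regiospecific phenol synthesis in which a 1-methoxy-3-siloxybuta-1,3-diene adds to a β-sulfinyl enone that serves as an ynone equivalent and the adduct aromatises by double elimination, 1-amino-3-siloxydienes being the more reactive relatives of that diene; it has not been shown on a 6-sulfonyl-2,3-dihydro-4H-pyran-4-one, whose β-carbon also bears the ring oxygen. Ring A (C4a–C5–C6–C7–C8–C8a) is closed by this [4+2] union of the four diene carbons with the C4a=C8a bond of ring C, six-membered by construction, and no other ring is formed. The stereocentres of 15 (C4a, C5, C8, C8a) are all erased on aromatisation and no bond to C2 is made or broken under these nearly neutral conditions, so the S configuration from step 2 is carried through. Two selectivities are needed: the orientation of the addition, which the polarity of both partners should secure (electron-rich diene terminus to the electrophilic β-carbon of the vinylogous ester, so that C7–O ends para to the acyl-bearing C4a, with both prenyl groups already fixed on C6 and C8 by the diene), and loss of sulfinate and not of O1 from C8a, which the far better leaving group should secure.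

**Compound list**
1 | 4,4-bis(methylsulfanyl)but-3-en-2-one | CC(=O)C=C(SC)SC | starting material
2 | lithium 4,4-bis(methylsulfanyl)buta-1,3-dien-2-olate | [Li+].C=C([O-])C=C(SC)SC | intermediate
3 | 1,1-bis(methylsulfanyl)-3-(trimethylsilyloxy)buta-1,3-diene | C=C(O[Si](C)(C)C)C=C(SC)SC | intermediate
4 | 4-methoxybenzaldehyde | COc1ccc(C=O)cc1 | starting material
5 | (5S)-5-hydroxy-5-(4-methoxyphenyl)-1,1-bis(methylsulfanyl)pent-1-en-3-one | COc1ccc([C@@H](O)CC(=O)C=C(SC)SC)cc1 | intermediate
6 | (2S)-2-(4-methoxyphenyl)-6-(methylsulfanyl)-2,3-dihydro-4H-pyran-4-one | COc1ccc([C@@H]2CC(=O)C=C(SC)O2)cc1 | intermediate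
7 | (2S)-6-(methanesulfonyl)-2-(4-methoxyphenyl)-2,3-dihydro-4H-pyran-4-one | COc1ccc([C@@H]2CC(=O)C=C(S(C)(=O)=O)O2)cc1 | intermediate
8 | 6-methylhept-5-en-2-one | CC(=O)CCC=C(C)C | starting material
9 | 1-bromo-3-methylbut-2-ene | CC(C)=CCBr | starting material
10 | lithium 6-methylhepta-1,5-dien-2-olate | [Li+].C=C([O-])CCC=C(C)C | intermediate
11 | 2,10-dimethylundeca-2,9-dien-6-one | CC(C)=CCCC(=O)CCC=C(C)C | intermediate
12 | (1E)-1-(dimethylamino)-7-methyl-2-(3-methylbut-2-en-1-yl)octa-1,6-dien-3-one | CN(C)/C=C(\CC=C(C)C)C(=O)CCC=C(C)C | intermediate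
13 | potassium (1E,3Z)-1-(dimethylamino)-7-methyl-2-(3-methylbut-2-en-1-yl)octa-1,3,6-trien-3-olate | [K+].CN(C)/C=C(\CC=C(C)C)/C([O-])=C/CC=C(C)C | intermediate
14 | (1E,3Z)-3-{[tert-butyl(dimethyl)silyl]oxy}-N,N,7-trimethyl-2-(3-methylbut-2-en-1-yl)octa-1,3,6-trien-1-amine | CN(C)/C=C(\CC=C(C)C)/C(O[Si](C)(C)C(C)(C)C)=C/CC=C(C)C | intermediate
15 | (2S)-7-{[tert-butyl(dimethyl)silyl]oxy}-5-(dimethylamino)-8a-(methanesulfonyl)-2-(4-methoxyphenyl)-6,8-bis(3-methylbut-2-en-1-yl)-2,3,4a,5,8,8a-hexahydro-4H-chromen-4-one (mixture at C4a, C5, C8, C8a) | COc1ccc([C@@H]2CC(=O)C3C(N(C)C)C(CC=C(C)C)=C(O[Si](C)(C)C(C)(C)C)C(CC=C(C)C)C3(S(C)(=O)=O)O2)cc1 | intermediate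
16 | (2S)-7-{[tert-butyl(dimethyl)silyl]oxy}-2-(4-methoxyphenyl)-6,8-bis(3-methylbut-2-en-1-yl)-2,3-dihydro-4H-chromen-4-one | COc1ccc([C@@H]2CC(=O)c3cc(CC=C(C)C)c(O[Si](C)(C)C(C)(C)C)c(CC=C(C)C)c3O2)cc1 | intermediate
17 | (2S)-7-hydroxy-2-(4-methoxyphenyl)-6,8-bis(3-methylbut-2-en-1-yl)-2,3-dihydro-4H-chromen-4-one (lespeflorin A1) | COc1ccc([C@@H]2CC(=O)c3cc(CC=C(C)C)c(O)c(CC=C(C)C)c3O2)cc1 | target

Total step count: 7. Longest linear sequence: 4 steps (steps 1, 2, 3, 7 or steps 4, 5, 6, 7).

**Steps most likely to fail**

Step 7 (proposed new method). Bond formation at the fully substituted C6 of the dienophile may be slow, so that displacement of the sulfonyl group by adventitious water or by released amine competes, or the first C–C bond may form without ring closure. The fallback sets out from 7 and from the potassium dienolate 13 (made from 12 as in step 6 but not silylated) and uses two separate ionic steps of known type. Enolate 13 (2.1 equiv, THF, −78 °C) would add to C6 of 7 and expel methanesulfinate, a conjugate addition–elimination of a ketone enolate on a β-sulfonyl enone. This would give (2S)-6-[(1E)-1-(dimethylamino)-7-methyl-2-(3-methylbut-2-en-1-yl)-3-oxoocta-1,6-dien-4-yl]-2-(4-methoxyphenyl)-2,3-dihydro-4H-pyran-4-one F1 as a mixture at the new side-chain centre. Warming F1 with AcOH in PhMe (60 °C) would close ring A by attack of the nucleophilic α-carbon of the vinylogous ester on the protonated enaminone carbon, and loss of dimethylamine and enolisation would then give the phenol. The fallback comes back to the route at 17.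

Step 2. Sulfur binding to the titanium catalyst may lower turnover and facial selectivity, and the acid stage may ionise the 4-methoxybenzylic alcohol (loss of enantiopurity or dehydration). The fallback sets out from 4 and puts the stereocentre in by the well-tried hetero-Diels–Alder reaction of aryl aldehydes. Aldehyde 4 and commercial (E)-1-methoxy-3-(trimethylsilyloxy)buta-1,3-diene under Ti(OiPr)4/(S)-BINOL catalysis, then CF3CO2H, would give (2S)-2-(4-methoxyphenyl)-2,3-dihydro-4H-pyran-4-one F2. Conjugate addition of methanethiol (MeSH, Et3N cat., CH2Cl2, 0 °C) would give (2S)-2-(4-methoxyphenyl)-6-(methylsulfanyl)oxan-4-one F3 as a mixture at C6. Chlorination at the sulfur-bearing ring carbon with N-chlorosuccinimide (CCl4, 0 °C) would give (2S)-6-chloro-2-(4-methoxyphenyl)-6-(methylsulfanyl)oxan-4-one F4, and dehydrochlorination with Et3N would restore the double bond. The fallback comes back to the route at 6.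

Step 3. The sulfonyl group on the acetal-level carbon may be lost by hydrolysis or by attack of 3-chlorobenzoate during oxidation and work-up. The fallback sets out from 6 and stops the oxidation at the sulfoxide (mCPBA, 1.0 equiv, CH2Cl2, −78 °C). This would give (2S)-6-(methanesulfinyl)-2-(4-methoxyphenyl)-2,3-dihydro-4H-pyran-4-one F5 as a mixture of sulfur epimers, a less electrophilic dienophile and the classical ynone equivalent for this phenol synthesis. Cycloaddition with 14 (PhMe, rt → 70 °C) would give (2S)-7-{[tert-butyl(dimethyl)silyl]oxy}-5-(dimethylamino)-8a-(methanesulfinyl)-2-(4-methoxyphenyl)-6,8-bis(3-methylbut-2-en-1-yl)-2,3,4a,5,8,8a-hexahydro-4H-chromen-4-one F6. F6 would aromatise by thermal syn-elimination of methanesulfenic acid and loss of dimethylamine. The fallback comes back to the route at 16, which is desilylated as in step 7.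

**Further compounds**
F1 | step 7 | (2S)-6-[(1E)-1-(dimethylamino)-7-methyl-2-(3-methylbut-2-en-1-yl)-3-oxoocta-1,6-dien-4-yl]-2-(4-methoxyphenyl)-2,3-dihydro-4H-pyran-4-one (mixture at the side-chain C4) | COc1ccc([C@@H]2CC(=O)C=C(C(CC=C(C)C)C(=O)/C(CC=C(C)C)=C/N(C)C)O2)cc1
F2 | step 2 | (2S)-2-(4-methoxyphenyl)-2,3-dihydro-4H-pyran-4-one | COc1ccc([C@@H]2CC(=O)C=CO2)cc1
F3 | step 2 | (2S)-2-(4-methoxyphenyl)-6-(methylsulfanyl)oxan-4-one (mixture at C6) | COc1ccc([C@@H]2CC(=O)CC(SC)O2)cc1
F4 | step 2 | (2S)-6-chloro-2-(4-methoxyphenyl)-6-(methylsulfanyl)oxan-4-one (mixture at C6) | COc1ccc([C@@H]2CC(=O)CC(Cl)(SC)O2)cc1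
F5 | step 3 | (2S)-6-(methanesulfinyl)-2-(4-methoxyphenyl)-2,3-dihydro-4H-pyran-4-one (mixture at sulfur) | COc1ccc([C@@H]2CC(=O)C=C(S(C)=O)O2)cc1
F6 | step 3 | (2S)-7-{[tert-butyl(dimethyl)silyl]oxy}-5-(dimethylamino)-8a-(methanesulfinyl)-2-(4-methoxyphenyl)-6,8-bis(3-methylbut-2-en-1-yl)-2,3,4a,5,8,8a-hexahydro-4H-chromen-4-one | COc1ccc([C@@H]2CC(=O)C3C(N(C)C)C(CC=C(C)C)=C(O[Si](C)(C)C(C)(C)C)C(CC=C(C)C)C3(S(C)=O)O2)cc1
A1 | direct plan | 1-(2,4-dihydroxyphenyl)ethan-1-one | CC(=O)c1ccc(O)cc1O
A2 | direct plan | 1-[2,4-dihydroxy-3,5-bis(3-methylbut-2-en-1-yl)phenyl]ethan-1-one | CC(=O)c1cc(CC=C(C)C)c(O)c(CC=C(C)C)c1O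
A3 | direct plan | 1-[4-(tert-butyldimethylsilyloxy)-2-hydroxy-3,5-bis(3-methylbut-2-en-1-yl)phenyl]ethan-1-one | CC(=O)c1cc(CC=C(C)C)c(O[Si](C)(C)C(C)(C)C)c(CC=C(C)C)c1O
A4 | direct plan | tert-butyl (E)-3-(4-methoxyphenyl)prop-2-en-1-yl carbonate | COc1ccc(/C=C/COC(=O)OC(C)(C)C)cc1
A5 | direct plan | 1-[4-(tert-butyldimethylsilyloxy)-2-{[(1S)-1-(4-methoxyphenyl)prop-2-en-1-yl]oxy}-3,5-bis(3-methylbut-2-en-1-yl)phenyl]ethan-1-one | COc1ccc([C@H](C=C)Oc2c(CC=C(C)C)c(O[Si](C)(C)C(C)(C)C)c(CC=C(C)C)cc2C(C)=O)cc1
A6 | direct plan | 1-[1-(tert-butyldimethylsilyloxy)ethenyl]-4-(tert-butyldimethylsilyloxy)-2-{[(1S)-1-(4-methoxyphenyl)prop-2-en-1-yl]oxy}-3,5-bis(3-methylbut-2-en-1-yl)benzene | COc1ccc([C@H](C=C)Oc2c(CC=C(C)C)c(O[Si](C)(C)C(C)(C)C)c(CC=C(C)C)cc2C(=C)O[Si](C)(C)C(C)(C)C)cc1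
A7 | direct plan | (2S)-4,7-bis(tert-butyldimethylsilyloxy)-2-(4-methoxyphenyl)-6,8-bis(3-methylbut-2-en-1-yl)-2H-chromene | COc1ccc([C@@H]2C=C(O[Si](C)(C)C(C)(C)C)c3cc(CC=C(C)C)c(O[Si](C)(C)C(C)(C)C)c(CC=C(C)C)c3O2)cc1
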